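**Plan**

- Retrosynthesis: after unmasking (two O-methyl ethers, three Boc groups), the target is cut at its two N–CH2 bonds at the chain ends, N(1)–C(1) and N(8)–C(8).
- Enabling feature: N(1) and N(8) are amide nitrogens bound to the primary carbons C(1) and C(8) of an unbranched chain. Each can therefore arrive already acylated, as an acidic enoyl-Boc imide N–H, and the chain fragment then holds N(4) as its only nitrogen. The two para-oxygenated benzene rings are the only rings and are bought.
- Forward, chain fragment: the N(4)–C(3) bond is made by N-alkylation of 4-aminobutan-1-ol with 3-bromopropan-1-ol, and N(4) is then Boc-protected to give the amino diol.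
- Forward, acyl fragment: (E)-4-methoxycinnamic acid is taken to its primary amide and then to the N-Boc acyl carbamate.
- Joining and end game: a twofold Mitsunobu alkylation attaches both acyl carbamates to the diol, and BBr3 then removes the methyl ethers and all Boc groups.
- Stereochemistry: there is no stereocentre. Both E double bonds come from the (E)-4-methoxycinnamic acid and are carried through unchanged.

Key step: step 5

Remark on the chemistry: the target is taken as the neutral free base drawn. Hydroxycinnamoyl amides can isomerise from E to Z in light, so all operations from step 3 onward are assumed to be run with light excluded.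

**Route**

Step 1
Reactants: 1 4-aminobutan-1-ol; 2 3-bromopropan-1-ol
Product: 3 4-[(3-hydroxypropyl)amino]butan-1-ol
Conditions: 1 (4 equiv), K2CO3, EtOH, 70 °C; excess 1 distilled off
Reagents that add atoms: none
Why: SN2 N-alkylation of a primary amine by a primary alkyl bromide, in which the large excess of 1 should suppress dialkylation and nitrogen should far outcompete the hydroxyl groups, so that only the N(4)–C(3) bond forms.

Step 2
Reactants: 3 4-[(3-hydroxypropyl)amino]butan-1-ol
Product: 4 tert-butyl N-(4-hydroxybutyl)-N-(3-hydroxypropyl)carbamate
Conditions: Boc2O (1.05 equiv), MeOH, 0 °C to rt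
Reagents that add atoms: di-tert-butyl dicarbonate, CC(C)(C)OC(=O)OC(=O)OC(C)(C)C
Why: Chemoselective carbamate formation (N-Boc protection), since a secondary amine should react with Boc2O much faster than primary alcohols when no acylation catalyst is present.

Step 3
Reactants: 5 (E)-4-methoxycinnamic acid
Product: 7 (E)-4-methoxycinnamamide, via (E)-4-methoxycinnamoyl chloride 6 (not isolated)
Conditions: (COCl)2, cat. DMF, CH2Cl2, 0 °C to rt; evaporate; then 28% aq. NH3, THF, 0 °C
Reagents that add atoms: ammonia, N
Why: Acid chloride formation under Vilsmeier-type catalysis followed by Schotten–Baumann aminolysis, a standard primary amide synthesis in which acyl substitution should be far faster than any conjugate addition, leaving the E alkene untouched.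

Step 4
Reactants: 7 (E)-4-methoxycinnamamide
Product: 9 tert-butyl N-[(E)-3-(4-methoxyphenyl)prop-2-enoyl]carbamate, via (E)-4-methoxycinnamoyl isocyanate 8 (not isolated)
Conditions: (COCl)2, ClCH2CH2Cl, 0 to 70 °C; evaporate; then t-BuOH, CH2Cl2, 0 °C to rt
Reagents that add atoms: oxalyl chloride, O=C(Cl)C(=O)Cl; tert-butanol, CC(C)(C)O
Why: Acyl isocyanate formation from a primary amide and oxalyl chloride followed by addition of an alcohol to the isocyanate, a known route to N-acyl carbamates of acrylamide-type amides; removing HCl before the alcohol is added should protect the new Boc group.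

Step 5
Reactants: 4 tert-butyl N-(4-hydroxybutyl)-N-(3-hydroxypropyl)carbamate; 9 tert-butyl N-[(E)-3-(4-methoxyphenyl)prop-2-enoyl]carbamate
Product: 12 N(1),N(4),N(8)-tri-Boc-N(1),N(8)-bis[(E)-4-methoxycinnamoyl]spermidine, via N(1)-monoalkylated alcohol 10 (not isolated), via N(8)-monoalkylated alcohol 11 (not isolated)
Conditions: 9 (2.4 equiv), PPh3 (2.6 equiv), DIAD (2.6 equiv, slow addition), THF, 0 °C to rt
Reagents that add atoms: none
Why: Twofold Mitsunobu N-alkylation: PPh3 adds to DIAD to give a betaine that deprotonates the N–H of 9, which is acidified by the flanking enoyl and Boc carbonyl groups, while each primary hydroxyl of 4 becomes an alkoxyphosphonium ion that the imide nitrogen displaces by SN2, first through 10 or 11 and then at the remaining arm. The closest known reaction type is the Mitsunobu alkylation of imide-type N–H pronucleophiles (phthalimide, imidodicarbonates, N-acyl and N-sulfonyl carbamates) by primary alcohols. No ring closes and no stereocentre is created; both new bonds, N(1)–C(1) and N(8)–C(8), are to unhindered primary carbons. The step needs N- over O-alkylation of the ambident anion, which displacement at an unhindered primary carbon by the more nucleophilic nitrogen terminus should secure. It also needs intermolecular displacement to beat capture of the alkoxyphosphonium ion by the N(4)-Boc carbonyl oxygen, which the excess of 9 and slow addition of DIAD at 0 °C should favour. The phenols are carried as methyl ethers so that the imide N–H is the only acidic site, and the neutral conditions should leave the E double bonds and all Boc groups intact.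

Step 6
Reactants: 12 N(1),N(4),N(8)-tri-Boc-N(1),N(8)-bis[(E)-4-methoxycinnamoyl]spermidine
Product: 14 N(1),N(8)-bis(coumaroyl)spermidine, via hydrobromide salt 13 (not isolated)
Conditions: BBr3 (12 equiv), CH2Cl2, −78 °C to rt; MeOH, 0 °C, evaporate; dilute aq. NH3 to pH 8–9, C18 chromatography
Reagents that add atoms: none
Why: Lewis-acid dealkylation with BBr3, which should cleave the two aryl methyl ethers (bromide attack at methyl of the boron-complexed ether) and the three tert-butyl carbamates (loss of the tert-butyl cation and CO2) while secondary amides and E-styrenyl double bonds persist; methanolysis of the borates and neutralisation of the amine salt should then free the target.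

**Compound list**

1 | 4-aminobutan-1-ol | NCCCCO | starting material
2 | 3-bromopropan-1-ol | OCCCBr | starting material
3 | 4-[(3-hydroxypropyl)amino]butan-1-ol | OCCCCNCCCO | intermediate
4 | tert-butyl N-(4-hydroxybutyl)-N-(3-hydroxypropyl)carbamate | OCCCCN(C(=O)OC(C)(C)C)CCCO | intermediate
5 | (E)-4-methoxycinnamic acid | COc1ccc(/C=C/C(=O)O)cc1 | starting material
6 | (E)-4-methoxycinnamoyl chloride (not isolated) | COc1ccc(/C=C/C(=O)Cl)cc1 | intermediate
7 | (E)-4-methoxycinnamamide | COc1ccc(/C=C/C(N)=O)cc1 | intermediate
8 | (E)-4-methoxycinnamoyl isocyanate (not isolated) | COc1ccc(/C=C/C(=O)N=C=O)cc1 | intermediate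
9 | tert-butyl N-[(E)-3-(4-methoxyphenyl)prop-2-enoyl]carbamate | COc1ccc(/C=C/C(=O)NC(=O)OC(C)(C)C)cc1 | intermediate
10 | tert-butyl N-(4-hydroxybutyl)-N-{3-[N-Boc-(E)-4-methoxycinnamoylamino]propyl}carbamate, the N(1)-monoalkylated alcohol (not isolated) | COc1ccc(/C=C/C(=O)N(C(=O)OC(C)(C)C)CCCN(C(=O)OC(C)(C)C)CCCCO)cc1 | intermediate
11 | tert-butyl N-(3-hydroxypropyl)-N-{4-[N-Boc-(E)-4-methoxycinnamoylamino]butyl}carbamate, the N(8)-monoalkylated alcohol (not isolated) | COc1ccc(/C=C/C(=O)N(C(=O)OC(C)(C)C)CCCCN(C(=O)OC(C)(C)C)CCCO)cc1 | intermediate
12 | N(1),N(4),N(8)-tri-Boc-N(1),N(8)-bis[(E)-4-methoxycinnamoyl]spermidine | COc1ccc(/C=C/C(=O)N(C(=O)OC(C)(C)C)CCCCN(C(=O)OC(C)(C)C)CCCN(C(=O)OC(C)(C)C)C(=O)/C=C/c2ccc(OC)cc2)cc1 | intermediate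
13 | N(1),N(8)-bis[(E)-4-hydroxycinnamoyl]spermidine hydrobromide (not isolated) | O=C(/C=C/c1ccc(O)cc1)NCCCC[NH2+]CCCNC(=O)/C=C/c1ccc(O)cc1.[Br-] | intermediate
14 | N(1),N(8)-bis(coumaroyl)spermidine, both double bonds E | O=C(/C=C/c1ccc(O)cc1)NCCCCNCCCNC(=O)/C=C/c1ccc(O)cc1 | target

**Totals**

Total step count: 6. Longest linear sequence: 4 steps (steps 3, 4, 5, 6 from acid 5; equally steps 1, 2, 5, 6 from amine 1).

**Steps most likely to fail**

1. Step 5.
- What may go wrong: the imide N–H may be too weakly acidic for the PPh3/DIAD betaine, so activation stalls and the alkoxyphosphonium ion alkylates the hydrazide by-product instead. The ambident anion may react at oxygen. The alkoxyphosphonium ion may be captured internally by the N(4)-Boc carbonyl oxygen with loss of the tert-butyl group. The second alkylation may remain incomplete.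
- Fallback: setting out from 4, both hydroxyls are converted with MsCl and Et3N in CH2Cl2 at 0 °C into tert-butyl N-[4-(methanesulfonyloxy)butyl]-N-[3-(methanesulfonyloxy)propyl]carbamate F1. The cesium salt of 9 (Cs2CO3, cat. n-Bu4NI, DMF, rt to 40 °C) then displaces both mesylates in a classical SN2 N-alkylation of an imide anion, which forms the same two bonds and rejoins the route at 12.

2. Step 6.
- What may go wrong: ether cleavage may stop short because boron complexes of the amine and amides precipitate. tert-Butyl cations released in the Lewis-acidic medium may alkylate the electron-rich rings. HBr may add to the styrenyl double bonds or isomerise them.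
- Fallback: setting out from 12, TFA in CH2Cl2 with anisole as cation scavenger (0 °C to rt) removes the three Boc groups, and basic work-up gives N(1),N(8)-bis[(E)-4-methoxycinnamoyl]spermidine F2. The two aryl methyl ethers are then cleaved without any Lewis acid by SN2 attack of thiolate at methyl (NaSEt, DMF, 110 °C), and adjustment to about pH 8 brings the route back at 14.

3. Step 4.
- What may go wrong: the moisture-sensitive acyl isocyanate may hydrolyse back to the amide. Residual HCl may strip the newly installed Boc group or add to the double bond.
- Fallback: setting out from 6 (made from 5 as in step 3), the acid chloride is added at 0 °C to the sodium salt of tert-butyl carbamate (BocNH2, NaH 2.2 equiv, THF). This N-acylation of a carbamate anion gives 9 directly after quenching with aqueous NH4Cl. Compounds 7 and 8 are bypassed and no new compound arises on this path (F0).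

Further compounds
F1 | step 5 | tert-butyl N-[4-(methanesulfonyloxy)butyl]-N-[3-(methanesulfonyloxy)propyl]carbamate | CS(=O)(=O)OCCCCN(C(=O)OC(C)(C)C)CCCOS(C)(=O)=O
F2 | step 6 | N(1),N(8)-bis[(E)-4-methoxycinnamoyl]spermidine | COc1ccc(/C=C/C(=O)NCCCCNCCCNC(=O)/C=C/c2ccc(OC)cc2)cc1
F0 | step 4 | none | none
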